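The flask holds 0.050 M of substrate against 0.0900 M of reagent, with 7.5 mM of free catalyst and 2.50 mM of capture agent, and its own course so far is the ash run, beside the cooler birch run.

| flask | substrate | reagent | capture agent | free catalyst | temperature | remark | time |
|---|---|---|---|---|---|---|---|
| ash | 0.050 M | 0.090 M | 2.5 mM | 7.5 mM | 25 °C | the very flask that is asked about, followed so far |  |
| birch | 0.050 M | 0.090 M | 2.5 mM | 7.5 mM | 20 °C | run made earlier |  |
| flask | 0.050 M | 0.0900 M | 2.50 mM | 7.5 mM | 25 °C |  | 4.0 h |

| run | time / min | target / % | substrate / % |
|---|---|---|---|
| ash | 40.0 | 39.5 | 11.9 |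
| ash | 80.0 | 44.9 | 7.3 |
| ash | 120 | 46.2 | 5.9 |
| ash | 150 | 46.1 | 5.8 |
| ash | 180 | 46.3 | 5.0 |
| ash | 240 | 45.3 | 3.3 |
| birch | 40.0 | 46.5 | 10.7 |
| birch | 80.0 | 54.2 | 5.7 |
| birch | 120 | 58.6 | 3.7 |
| birch | 150 | 57.7 | 3.3 |
| birch | 180 | 59.5 | 3.2 |
| birch | 240 | 59.4 | 3.4 |

(standard deviation of a reading: 0.5 percentage points)
- summer: at 4.0 h take out 90 % of the target then present, then wait 8.0 h
- spring: at 4.0 h add free catalyst, 100 % of the amount charged, then wait 8.0 h
- autumn: at 4.0 h add reagent, 50.0 % of the amount charged, then wait 8.0 h
- dusk: change nothing and wait 8.0 h more
- dawn: at 4.0 h raise the temperature by 20 K, then wait 8.0 h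
- target taken out counts as made
- the earlier runs were read with a standard deviation of 0.5 percentage points
- additions bring no volume worth counting
- target, in percent of the substrate first charged, at 4.0 h
- which option adds most target ("none" when 2 percentage points or less is all one gets) (summer / spring / autumn / dusk / dawn / none)
- target present, with what was taken out counted in, in percent of the substrate first charged, after summer
- target present, with what was taken out counted in, in percent of the substrate first charged, after dusk

Follow one substrate molecule to its fork: it becomes target or it goes elsewhere. In ash, up to the first reading, target gained per substrate lost comes to 0.448; this fork share φ, a running selectivity, is the quantity carried on. Birch gives 0.521, more than ash, so warmth lowers φ and dawn promises nothing.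

What is the 3.3 % of substrate last read in ash worth in target? One way multiplies it by φ and gets 1.5 percentage points. The other way reads the last stretch of ash itself: from 120 min to 240 min substrate falls by 2.6 points, for which φ promises 1.2 points, yet target moves by −0.9 points, with a scatter of 0.5 points on each reading. The two ways part, and the first cheats: it carries the early fork into a late flask where substrate leaves without becoming target.

So waiting adds nothing, and the mean of the last four ash readings, 46.0 %, is this reckoning's value for now, for dusk and for summer, as no reading shows target flowing back. Reagent stands in excess: at one reagent per target, 0.0673 M remains, yet target in ash reads 46.2 % at 120 min and 45.3 % at 240 min, so this reckoning expects nothing from autumn either. That leaves the catalyst. The unseen share of birch, the charge minus target and substrate, falls from 42.8 % to 37.7 % between 40.0 min and 120 min, so the unseen share holds a pool of about 5.1 points that can still become target. Borrowing that pool for ash and reopening the fork with fresh free catalyst gives 3.8 points against a margin of 2 points, so this reckoning picks spring.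

The forecast differs on that choice, with 45.9 % now, 46.5 % after summer, 46 % after dusk and none as the best option, holding that “More catalyst or reagent can only reach that residue”.

The flask gives 45.4 %, with 45.4 % after summer and 45.4 % after dusk; the best option is spring, which adds 5.2 points.

    substrate + free catalyst ⇌ free catalyst + open intermediate (K = 1.20, k = 1.50 /M/s, Ea = 48.0 kJ/mol, ΔH = −58.0 kJ/mol)
    free catalyst + open intermediate ⇌ catalyst intermediate (K = 8.50 /M, k = 1.20 /M/s, Ea = 50.0 kJ/mol, ΔH = −20.0 kJ/mol)
    reagent + catalyst intermediate → free catalyst + target (k = 0.290 /M/s, Ea = 52.0 kJ/mol)
    free catalyst → spent catalyst (k = 6.20 × 10⁻⁴ /s, Ea = 91.0 kJ/mol)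
    open intermediate + capture agent → trapped intermediate (k = 0.0670 /M/s, Ea = 49.0 kJ/mol)
    substrate + open intermediate → side product (k = 0.0190 /M/s, Ea = 61.0 kJ/mol)
    (constants at 25 °C)

At 240 min the flask holds >99.9 % of its catalyst as spent catalyst, beside 4.18 % of substrate and 4.93 % of open intermediate. Spring adds 5.2 points to this flask, and 0.038 points to the same flask run without the reaction of free catalyst to spent catalyst. Left alone to 2400 min, this flask loses substrate down to 0.392 % at φ = 3.94 × 10⁻⁴. The repeat at 50 °C ends with 100 % spent catalyst, 40.9 % of substrate and 4.86 % of target, a φ of 0.0822.

The data were computed on assumed constants; the scatter is artificial.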